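The numbers in the tables come from a simulation for an exercise; the scatter is artificial.

The leftover comes first. In the north-west run at 120 min, substrate and target together account for 33.2%, so 66.8% of the charge sits in a stage we do not read. In that run substrate leaves early, and target arrives late.

| setting | north-west | south-east | dusk | summer | spring |
|---|---|---|---|---|---|
| substrate | 0.17 M | 0.66 M | 0.33 M | 0.33 M | 0.33 M |
| partner | 2.5 equiv | 2.5 equiv | 2.50 equiv | 2.50 equiv | 2.50 equiv |
| protic impurity | 6.6 mM | 6.6 mM | 6.60 mM | 6.60 mM | 6.60 mM |
| free catalyst | 0.066 mol% | 0.066 mol% | 0.066 mol% | 0.066 mol% | 0.066 mol% |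
| second catalyst | 5 mol% | 5 mol% | 5 mol% | 5 mol% | 5 mol% |
| temperature | −20 °C | 0 °C | 15 °C | −15 °C | 0 °C |
| remark | run made earlier | run made earlier |  |  |  |
| time |  |  | 80 min | 80 min | 80 min |

| run | time / min | target / % | substrate / % |
|---|---|---|---|
| north-west | 50.0 | 10.0 | 19.3 |
| north-west | 120 | 31.9 | 1.3 |
| north-west | 240 | 59.7 | 0 |
| north-west | 480 | 84.1 | 0.6 |
| south-east | 25.0 | 89.3 | 0 |
| south-east | 60.0 | 100.1 | 0 |
| south-east | 120 | 100.0 | 0.1 |
| south-east | 180 | 98.9 | 0 |

(scatter of a reading: 1 percentage point)

- the numbers in the tables scatter by 1 percentage point (one standard deviation)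
- a reading or a percentage of target counts all its forms, free or not

- which flask leads in amount of target, in percent of the substrate charged ("all alike" within 1.5 percentage points) (dusk / summer / spring / all alike)
- how much target is there at the end, in percent of the substrate charged: dusk
- how much target is there at the end, in percent of the substrate charged: summer
- how much target is there at the end, in percent of the substrate charged: spring

For whoever takes over the bench: at 5 mol%, each second catalyst must turn over 20.0 times (its turnover number) to finish a flask. We assume that, at fixed equivalents and loadings, both second catalyst and partner scale with the charge. Turnovers per minute then go with the charge squared.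

So we count the charge clock, 523 M^2 s: charge squared times time, here for each new flask. At fixed equivalents and loadings, equal clocks at equal temperature should give equal percent. We ignore the falling partner and the start-up.

One clock length is the stretch that cuts the target still missing by the factor e. South-east, at 0 °C, reached 89.3% on 653 M^2 s, so one clock length there reads 292 M^2 s. North-west, at −20 °C, gives a longer one, 447 M^2 s.

When you come, we expect spring at 83.3% and summer at 68.9%; for summer we borrow the north-west length, although summer is warmer than that run. Dusk has the same clock and is warmer than both others, and our colder run read the longer length, so we rank dusk first. Do not dilute: at fixed equivalents and loadings, the clock goes with the square of the charge.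

The forecast says dusk leads, with 98.5%, 72% and 95% for dusk, summer and spring, citing “a weak temperature effect”; its spring stands above ours.

Spring gives 87.8%, summer 71.2% and dusk 95.5%, so dusk leads.

    second catalyst + target ⇌ idle complex (K = 0.0900 M⁻¹, k = 0.0170 M⁻¹ s⁻¹, Ea = 40.0 kJ mol⁻¹, ΔH = −9.00 kJ mol⁻¹)
    substrate + free catalyst → free catalyst + open intermediate (k = 25.0 M⁻¹ s⁻¹, Ea = 48.0 kJ mol⁻¹)
    partner + protic impurity → quenched reagent (k = 6.10 M⁻¹ s⁻¹, Ea = 50.0 kJ mol⁻¹)
    partner + catalyst intermediate → second catalyst + target (k = 2.60 M⁻¹ s⁻¹, Ea = 44.0 kJ mol⁻¹)
    second catalyst + open intermediate ⇌ catalyst intermediate (K = 0.0180 M⁻¹, k = 1.30 M⁻¹ s⁻¹, Ea = 47.0 kJ mol⁻¹, ΔH = −26.0 kJ mol⁻¹)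
    (constants at 0 °C)

In spring at 80.0 min, substrate stands at 0% and open intermediate at 12.2%. Our clock read 4.5 percentage points low there. Left until 800 min, spring's clock reaches 5230 M^2 s, which is 17.9 lengths, and the flask stands at 100%.

Take summer's recipe with 0.56 M of substrate, equivalents and loadings held. Its clock is 1510 M^2 s, and the north-west length gives 96.6%. The computed neighbour holds 95.7% target, with 4.32% open intermediate.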